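The earlier runs and the new flask are calculated for substances that don't exist; noise was put on by code.

I began with a subtraction, the easiest step on the board, since epsilon, alpha, gamma and beta share their charges and differ in how those charges go in.

| setting | birch | ash | maple | epsilon | alpha | gamma | beta |
|---|---|---|---|---|---|---|---|
| substrate | 0.10 M | 0.067 M | 0.15 M | 0.10 M | 0.10 M | 0.10 M (fed, over 15 min) | 0.10 M |
| partner | 0.11 M | 0.11 M | 0.11 M | 0.110 M | 0.110 M | 0.110 M | 0.110 M |
| reagent | 0.20 M | 0.20 M | 0.20 M | 0.200 M (fed, over 15 min) | 0.200 M | 0.200 M | 0.200 M (fed, over 4.0 min) |
| remark | run made earlier | run made earlier | run made earlier | all else is in the flask from the start; the feed brings no volume worth counting | everything together at the start | all else is in the flask from the start; the feed brings no volume worth counting | all else is in the flask from the start; the feed brings no volume worth counting |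
| time |  |  |  | 40 min | 40 min | 40 min | 40 min |

- birch (time / min: target / %, substrate / %): 4.00: 13.6, 71.5; 8.00: 27.7, 60.0; 12.0: 31.9, 49.9; 15.0: 31.4, 46.5; 20.0: 31.0, 41.2; 25.0: 30.9, 36.1
- ash (time / min: target / %, substrate / %): 2.50: 8.8, 77.1; 4.00: 16.5, 71.2; 8.00: 28.4, 56.8; 12.0: 33.4, 44.8; 20.0: 36.8, 33.0; 30.0: 37.1, 24.4
- maple (time / min: target / %, substrate / %): 5.00: 16.5, 70.7; 10.0: 25.2, 59.3; 15.0: 27.4, 53.8; 20.0: 25.0, 49.7; 25.0: 25.3, 45.8; 30.0: 24.2, 45.6

(readings scatter by 1 percentage point)

- which flask leads in amount of target, in percent of the substrate charged ("all alike" within 1.5 percentage points) (epsilon / alpha / gamma / beta / all alike)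
- how much target is there at the end, in percent of the substrate charged: epsilon
- how much target is there at the end, in percent of the substrate charged: alpha
- how much target is there at the end, in percent of the substrate charged: gamma
- how much target is there at the end, in percent of the substrate charged: beta

- percentages count the substrate that a species holds: one homo product counts as two
- steps under discussion: substrate + reagent -> open intermediate; reagent + partner -> second intermediate; open intermediate + second intermediate -> target; 2 open intermediate -> homo product; target <-> isomer of the product

In the birch run, which has alpha's charges put in together, the substrate's first-order pace over the first 4.00 min was 0.0839 min⁻¹, faster than the 0.0264 min⁻¹ between 20.0 min and 25.0 min. So I took something to have pulled reagent away in the first instants, and the step on offer is reagent + partner. If that step is treated as finished first, what it leaves is 0.0900 M, the spare reagent, the charge of reagent less the charge of partner. That is less than the 0.10 M of substrate, so for the substrate, reagent is the limiting reagent, and I expected a floor of 10.0% of substrate.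

The earlier runs tested the subtraction. In maple the same reckoning gives a floor of 40.0%, and its last two readings, 45.8% and 45.6%, stood close together and still above it. In ash the spare exceeded the substrate charge, and substrate kept falling, to 24.4%.

For the middle of birch I took the spare reagent to be making open intermediate, which met second intermediate to give target. Between 12.0 min and 25.0 min target read 31.9% to 30.9% while substrate fell from 49.9% to 36.1%, so I read fresh target as passing on to its isomer at about the pace it formed.

Towards the end, then, I expected target to stay level. By my reckoning a feed in epsilon, gamma or beta shifts when the spare reaches the substrate, not the charges it is reckoned from, and the slow feeds end at 15 min, with 25.0 min still to run. So I committed to the mean of the last two target readings of birch, 30.9%, for each flask, and to all alike within 1.5 percentage points.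

The forecast parted from me on the leader: it named gamma, with 34% there against 32% for epsilon, 31% for alpha and 31.5% for beta, on the ground that “Gamma keeps open intermediate lowest, so least homo”.

The flasks gave 31.4% in epsilon, 31.0% in alpha, 31.3% in gamma and 31.1% in beta, so the answer is all alike.

    substrate + reagent → open intermediate (k = 0.800 M⁻¹ min⁻¹)
    reagent + partner → second intermediate (k = 6.10 M⁻¹ min⁻¹)
    open intermediate + second intermediate → target (k = 5.40 M⁻¹ min⁻¹)
    2 open intermediate → homo product (k = 0.690 M⁻¹ min⁻¹)
    target ⇌ isomer of the product (K = 1.60, k = 0.0620 min⁻¹)

Alpha, left until 400 min, held substrate at 10.4% against my reckoned floor of 10.0%, with reagent down to 0.187% of its charge. The neighbour of beta with 0.50 M of reagent takes the same subtraction: its spare is 0.390 M, more than the substrate charge. Taking away the substrate's 0.10 M as well leaves 58.0% of that reagent charge. After 40.0 min that flask stood at 58.0% of its reagent, with substrate at 0.0114% and target at 38.7%.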